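Overview: the bought 6-methoxycoumarin bicycle carries on O7 the chain O7–C1H2–C2H=C3(CH3)–C4H(OH)–C5H2–C6H2–C7(CH3)2OH. The strategy rests on its 1,4-dioxygenated E-trisubstituted 2-ene unit, in which O7–C1 and C4–OH flank C2=C3.
Disconnection 1, after unmasking a silyl ether on the C7 hydroxyl: the O7–C1 bond, read as the 1,4-adduct of the acidic coumarin 7-OH across an enantiopure 2-methyl-2-vinyloxirane under zerovalent palladium catalysis.
Disconnection 2: vinyl epoxide from epoxy aldehyde (Wittig), from epoxy alcohol (Sharpless epoxidation, which sets C4), from E-allylic alcohol (SeO2), from sulcatone plus a methyl Grignard reagent.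
Ring order: no ring of the target is built. The coumarin is purchased, and the oxirane is a transient ring made in step 4 and opened in step 7.

Key step: step 7

Assumption: side-chain atoms are labelled C1 (OCH2) to C8 from the ether oxygen O7, the stereocentre C4 reads R from the SMILES, and the usual empirical face rule of the titanium–tartrate epoxidation is taken to hold for the allylic alcohol used here (to be confirmed by Mosher analysis of the free C4 carbinol after the key step).

Step 1
Reactants: 1 6-methylhept-5-en-2-one (sulcatone); 2 methylmagnesium bromide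
Product: 4 2,6-dimethylhept-5-en-2-ol, via bromomagnesium alkoxide 3 (not isolated)
Conditions: MeMgBr (1.2 equiv), THF, 0 °C to rt; then sat. aq. NH4Cl
Reagents that add atoms: methylmagnesium bromide (compound 2), C[Mg]Br
Why: Grignard addition of a methyl nucleophile to an unhindered methyl ketone is reliable, the remote trisubstituted alkene is inert, and no stereocentre arises because the new carbinol carbon carries two methyl groups.

Step 2
Reactants: 4 2,6-dimethylhept-5-en-2-ol
Product: 5 triethyl[(2,6-dimethylhept-5-en-2-yl)oxy]silane
Conditions: Et3SiOTf (1.2 equiv), 2,6-lutidine (2 equiv), CH2Cl2, 0 °C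
Reagents that add atoms: triethylsilyl triflate, CC[Si](CC)(CC)OS(=O)(=O)C(F)(F)F
Why: Silyl triflate silylation is the standard way to cap a hindered tertiary alcohol, and the mask stops this oxygen from later attacking the epoxide or the allylpalladium unit as an internal nucleophile.

Step 3
Reactants: 5 triethyl[(2,6-dimethylhept-5-en-2-yl)oxy]silane
Product: 7 (E)-2,6-dimethyl-6-(triethylsilyloxy)hept-2-en-1-ol, via enal 6 (not isolated)
Conditions: SeO2 (0.3 equiv), t-BuOOH (in decane, 2.5 equiv), CH2Cl2, 0 °C to rt; crude mixture, NaBH4, MeOH, 0 °C
Reagents that add atoms: tert-butyl hydroperoxide, CC(C)(C)OO (net oxygen source, relayed through catalytic SeO2, O=[Se]=O)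
Why: The Riley allylic oxidation (ene reaction, then 2,3-sigmatropic shift) attacks the more substituted alkene terminus and should functionalise the E-methyl group selectively, and borohydride returns the over-oxidised portion (enal 6) to the same E-allylic alcohol.

Step 4
Reactants: 7 (E)-2,6-dimethyl-6-(triethylsilyloxy)hept-2-en-1-ol
Product: 8 {(2R,3R)-2-methyl-3-[3-methyl-3-(triethylsilyloxy)butyl]oxiran-2-yl}methanol
Conditions: Ti(OiPr)4 (10 mol %), D-(−)-diisopropyl tartrate (12 mol %), anhydrous t-BuOOH (2 equiv), 4 Å molecular sieves, CH2Cl2, −20 °C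
Reagents that add atoms: tert-butyl hydroperoxide, CC(C)(C)OO
Why: In the Sharpless asymmetric epoxidation the allylic hydroxyl binds the titanium–tartrate complex, which delivers the peroxide oxygen to one alkene face; since L-(+)-tartrate gives 2S,3S-epoxides from E-allylic alcohols, the D-(−)-ester should give the 2R,3R-epoxide, whose secondary carbon is the future C4 (R), with the E geometry of 7 copied into the trans relation of CH2OH and side chain.

Step 5
Reactants: 8 {(2R,3R)-2-methyl-3-[3-methyl-3-(triethylsilyloxy)butyl]oxiran-2-yl}methanol
Product: 9 (2S,3R)-2-methyl-3-[3-methyl-3-(triethylsilyloxy)butyl]oxirane-2-carbaldehyde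
Conditions: SO3·pyridine (3 equiv), DMSO, Et3N (6 equiv), CH2Cl2, 0 °C
Reagents that add atoms: none
Why: The Parikh–Doering oxidation (activated DMSO) runs under basic conditions that spare the trisubstituted epoxide and the silyl ether, stops at the aldehyde, and cannot epimerise the quaternary alpha carbon (its descriptor changes from R to S only because CHO outranks the ring carbon).

Step 6
Reactants: 9 (2S,3R)-2-methyl-3-[3-methyl-3-(triethylsilyloxy)butyl]oxirane-2-carbaldehyde; 10 methyltriphenylphosphonium bromide
Product: 12 (2R,3R)-2-ethenyl-2-methyl-3-[3-methyl-3-(triethylsilyloxy)butyl]oxirane, via methylenetriphenylphosphorane 11 (not isolated)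
Conditions: Ph3PCH3Br (1.5 equiv), KN(SiMe3)2 (1.4 equiv), THF, 0 °C; then 9, −78 °C to 0 °C
Reagents that add atoms: methyltriphenylphosphonium bromide (compound 10), C[P+](c1ccccc1)(c1ccccc1)c1ccccc1.[Br-]
Why: Wittig methylenation of a non-enolisable epoxy aldehyde with the lithium-free ylide at low temperature is a standard entry to vinyl epoxides and touches neither oxirane stereocentre.

Step 7
Reactants: 12 (2R,3R)-2-ethenyl-2-methyl-3-[3-methyl-3-(triethylsilyloxy)butyl]oxirane; 13 scopoletin (7-hydroxy-6-methoxy-2H-chromen-2-one)
Product: 15 7-{[(2E,4R)-4-hydroxy-3,7-dimethyl-7-(triethylsilyloxy)oct-2-en-1-yl]oxy}-6-methoxy-2H-chromen-2-one, via pi-allyl Pd(PPh3)2 alkoxide zwitterion 14 (not isolated)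
Conditions: Pd2(dba)3·CHCl3 (2.5 mol %), PPh3 (15 mol %), 13 (1.2 equiv), degassed THF, slow addition of 12 at 0 °C, then rt until regio- and geometric equilibration is complete; no added base
Reagents that add atoms: none
Why: Zerovalent palladium adds to the vinyl group of 12 anti to the allylic tertiary C3–O bond and ionises it, giving the divalent pi-allylpalladium alkoxide 14 that spans C1–C3, and this alkoxide at once takes the proton of the 7-OH of 13 (pKa about 8), so the aryloxide is born next to its electrophile and no external base ever meets the lactone. The aryloxide then attacks the unsubstituted terminus C1, which makes the O7–C1 bond, leaves the double bond at C2=C3, frees the C4 hydroxyl and returns zerovalent palladium; the closest known reaction type is the neutral Tsuji–Trost 1,4-addition of phenols and other acidic pronucleophiles to isoprene monoxide, here with one more alkyl group on the carbinol carbon. No ring is closed (the oxirane is opened) and no stereocentre is created: C3 turns sp2, while C4 keeps the R configuration fixed in step 4 because neither its C–O nor its C–H bond is touched. The step needs C1 over C3 attack and E over Z geometry, and both are left to equilibration: an aryloxide of this acidity is a competent leaving group toward zerovalent palladium, so attack at the crowded tertiary terminus is reversible, and syn/anti interchange of the allyl unit puts the larger carbinol branch syn, which maps onto the E alkene in which C1 is cis to the C3 methyl group. The primary ether of the trisubstituted alkene is the thermodynamic sink, whereas the C4 hydroxyl cannot ionise, so the material should funnel to 15. The substrate secures the rest: the triethylsilyl group removes the only internal nucleophile, slow addition of 12 to excess phenol keeps protonation and capture ahead of hydride shift or proton loss from 14, and every atom of both partners ends up in the product.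

Step 8
Reactants: 15 7-{[(2E,4R)-4-hydroxy-3,7-dimethyl-7-(triethylsilyloxy)oct-2-en-1-yl]oxy}-6-methoxy-2H-chromen-2-one
Product: 16 7-{[(2E,4R)-4,7-dihydroxy-3,7-dimethyloct-2-en-1-yl]oxy}-6-methoxy-2H-chromen-2-one (CNP0197418.1)
Conditions: HF·pyridine, excess pyridine, THF, 0 °C to rt
Reagents that add atoms: none
Why: Fluoride-driven desilylation of a triethylsilyl ether in a pyridine-buffered medium is mild enough to leave the allylic carbinol, the allyl aryl ether, the new tertiary alcohol and the lactone unionised and intact, so C4 stays R and C2=C3 stays E.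

Compound list
1 | 6-methylhept-5-en-2-one (sulcatone) | CC(=O)CCC=C(C)C | starting material
2 | methylmagnesium bromide | C[Mg]Br | starting material
3 | bromomagnesium 2,6-dimethylhept-5-en-2-olate (not isolated) | CC(C)=CCCC(C)(C)O[Mg]Br | intermediate
4 | 2,6-dimethylhept-5-en-2-ol | CC(C)=CCCC(C)(C)O | intermediate
5 | triethyl[(2,6-dimethylhept-5-en-2-yl)oxy]silane | CC(C)=CCCC(C)(C)O[Si](CC)(CC)CC | intermediate
6 | (E)-2,6-dimethyl-6-(triethylsilyloxy)hept-2-enal (not isolated) | O=C/C(C)=C/CCC(C)(C)O[Si](CC)(CC)CC | intermediate
7 | (E)-2,6-dimethyl-6-(triethylsilyloxy)hept-2-en-1-ol | OC/C(C)=C/CCC(C)(C)O[Si](CC)(CC)CC | intermediate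
8 | {(2R,3R)-2-methyl-3-[3-methyl-3-(triethylsilyloxy)butyl]oxiran-2-yl}methanol | OC[C@@]1(C)O[C@@H]1CCC(C)(C)O[Si](CC)(CC)CC | intermediate
9 | (2S,3R)-2-methyl-3-[3-methyl-3-(triethylsilyloxy)butyl]oxirane-2-carbaldehyde | O=C[C@@]1(C)O[C@@H]1CCC(C)(C)O[Si](CC)(CC)CC | intermediate
10 | methyltriphenylphosphonium bromide | C[P+](c1ccccc1)(c1ccccc1)c1ccccc1.[Br-] | starting material
11 | methylenetriphenylphosphorane (not isolated) | C=P(c1ccccc1)(c1ccccc1)c1ccccc1 | intermediate
12 | (2R,3R)-2-ethenyl-2-methyl-3-[3-methyl-3-(triethylsilyloxy)butyl]oxirane | C=C[C@@]1(C)O[C@@H]1CCC(C)(C)O[Si](CC)(CC)CC | intermediate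
13 | scopoletin (7-hydroxy-6-methoxy-2H-chromen-2-one) | COc1cc2ccc(=O)oc2cc1O | starting material
14 | pi-allyl Pd(PPh3)2 alkoxide zwitterion, drawn in its C1-bound sigma form (not isolated) | c1ccccc1[P+](c1ccccc1)(c1ccccc1)[Pd-]([P+](c1ccccc1)(c1ccccc1)c1ccccc1)C/C=C(\C)[C@H]([O-])CCC(C)(C)O[Si](CC)(CC)CC | intermediate
15 | 7-{[(2E,4R)-4-hydroxy-3,7-dimethyl-7-(triethylsilyloxy)oct-2-en-1-yl]oxy}-6-methoxy-2H-chromen-2-one | COc1cc2ccc(=O)oc2cc1OC/C=C(\C)[C@H](O)CCC(C)(C)O[Si](CC)(CC)CC | intermediate
16 | 7-{[(2E,4R)-4,7-dihydroxy-3,7-dimethyloct-2-en-1-yl]oxy}-6-methoxy-2H-chromen-2-one (CNP0197418.1) | COc1cc2ccc(=O)oc2cc1OC/C=C(\C)[C@H](O)CCC(C)(C)O | target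

Total step count: 8
Longest linear sequence: 8 steps (1 to 16)

Steps most likely to fail

1. Step 7 (key step).
- What may go wrong:
  - Capture at the tertiary allyl terminus may not revert fast enough.
  - Syn/anti equilibration may stay incomplete, so the alkene geometry erodes.
  - The ionised epoxide may collapse before the aryloxide arrives, by hydride shift, by proton loss, or by closure of the C4 oxygen onto C1.
- Fallback: it sets out from 12 and replaces the catalysis with a two-stage ionic sequence. TiCl4 in CH2Cl2 at −80 °C cleaves the tertiary allylic C3–O bond with chloride entering at C1. This SN2′-type opening is known for 2-methyl-2-vinyloxirane and leaves the C4–O bond untouched. It should give (2E,4R)-1-chloro-3,7-dimethyl-7-(triethylsilyloxy)oct-2-en-4-ol F1. Williamson etherification of 13 with F1 (K2CO3, DMF, rt) then forms the same O7–C1 bond by direct SN2 displacement and comes back to the route at 15.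

2. Step 3.
- What may go wrong:
  - The allylic oxidation may stall at low conversion.
  - It may run on past the aldehyde stage.
  - Acidic selenium species may strip part of the silyl group.
- Fallback: it sets out from 5 and builds the E-allylic alcohol by cleavage and olefination instead of C–H oxidation. Ozonolysis (O3, CH2Cl2, −78 °C, then Me2S) should give 4-methyl-4-(triethylsilyloxy)pentanal F2. An E-selective Wittig reaction with the stabilised ylide ethyl 2-(triphenylphosphoranylidene)propanoate (CH2Cl2, rt) should give ethyl (E)-2,6-dimethyl-6-(triethylsilyloxy)hept-2-enoate F3. Reduction with iBu2AlH (CH2Cl2, −78 °C) comes back to the route at 7.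

3. Step 6.
- What may go wrong:
  - The epoxy aldehyde may degrade on handling.
  - Addition to its neopentyl-like carbonyl may be sluggish.
  - The basic ylide may open the oxirane.
- Fallback: it sets out from 7 and reverses the order of olefination and epoxidation.
  - MnO2 (CH2Cl2, rt) gives enal 6, here isolated.
  - Methylenation of this robust enal with ylide 11 should give (E)-triethyl[(2,6-dimethylocta-5,7-dien-2-yl)oxy]silane F4.
  - A Shi epoxidation follows, with 1,2:4,5-di-O-isopropylidene-β-D-erythro-2,3-hexodiulo-2,6-pyranose (the D-fructose-derived ketone) and KHSO5, in buffered MeCN–dimethoxymethane–water at 0 °C.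
  - It should oxidise only the electron-richer trisubstituted alkene of the diene, in the R,R sense, and comes back to the route at 12, bypassing 8 and 9.

Further compounds
F1 | step 7 | (2E,4R)-1-chloro-3,7-dimethyl-7-(triethylsilyloxy)oct-2-en-4-ol | ClC/C=C(\C)[C@H](O)CCC(C)(C)O[Si](CC)(CC)CC
F2 | step 3 | 4-methyl-4-(triethylsilyloxy)pentanal | O=CCCC(C)(C)O[Si](CC)(CC)CC
F3 | step 3 | ethyl (E)-2,6-dimethyl-6-(triethylsilyloxy)hept-2-enoate | CCOC(=O)/C(C)=C/CCC(C)(C)O[Si](CC)(CC)CC
F4 | step 6 | (E)-triethyl[(2,6-dimethylocta-5,7-dien-2-yl)oxy]silane | C=C/C(C)=C/CCC(C)(C)O[Si](CC)(CC)CC
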